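## Retrosynthetic overview

- The plan rests on one feature of ring B (the benzenoid ring of the naphthoquinone): the aroyl carbon on C6 and the CH2 arm on C7 are ortho neighbours, and C6 sits next to the C5 oxygen. This 1-alkyl-2-acyl-3-oxy pattern is what a 3-alkoxyaryne gives when it inserts into the C(=O)–CH2 bond of a β-ketoester.
- Key disconnection: the C6–C(=O) and C7–CH2 bonds, made in one operation from the 5-methoxy-6,7-naphthalyne (as its ortho-silyl triflate) and the orsellinoyl β-ketoester (as its dimethyl ether).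
- Aryne precursor: ring B is built onto a purchased trimethoxybenzene (ring A) by lateral acetonylation of a toluate and Claisen ring closure to the naphthalene-5,7-diol. C7 carbamate, C5 methyl ether, carbamate-directed C6 silylation and triflation follow.
- After the key step: the arylacetic acid is joined to acetoacetate and lactonised to the 4-hydroxy-2-pyranone. Last, BBr3 removes all six methyl ethers and air takes ring A to the 2-hydroxy-1,4-quinone.
- Ring order: ring A (purchased) → ring B (step 4) → orsellinoyl ring (purchased) → pyranone ring (step 14); quinone oxidation level last (step 15).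

Key step: step 11

Remark on numbering: the naphthalene carbons keep the locants of the target quinone throughout (C1–C4 = ring A, the later quinone ring; C5–C8 = ring B).
Remark on intermediates: lithiated arenes and enolates are treated as conjugate bases of the numbered compounds and carry no numbers of their own.

## Route

Step 1
Reactants: 1 2,4,5-trimethoxybenzoic acid
Product: 2 3,4,6-trimethoxy-2-methylbenzoic acid
Conditions: s-BuLi (2.2 equiv), TMEDA (2.2 equiv), THF, −78 °C; MeI, −78 °C → rt; aq. HCl
Reagents that add atoms: iodomethane, CI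
Why: Directed ortho-metalation of the unprotected benzoic acid: C6 is the only position ortho to the lithium carboxylate and is also flanked by the C5 methoxy group, so s-BuLi/TMEDA at −78 °C should lithiate there and not at C3 between two methoxy groups, and iodomethane then methylates the aryllithium.

Step 2
Reactants: 2 3,4,6-trimethoxy-2-methylbenzoic acid
Product: 3 methyl 3,4,6-trimethoxy-2-methylbenzoate
Conditions: MeI, K2CO3, DMF, rt
Reagents that add atoms: iodomethane, CI
Why: SN2 O-alkylation of the carboxylate, which avoids the poor reactivity of a 2,6-disubstituted benzoic acid in Fischer esterification.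

Step 3
Reactants: 3 methyl 3,4,6-trimethoxy-2-methylbenzoate; 4 N-methoxy-N-methylacetamide
Product: 5 methyl 3,4,6-trimethoxy-2-(2-oxopropyl)benzoate
Conditions: LiN(iPr)2 (2.2 equiv), THF, −78 °C; then 4, −78 → −20 °C; aq. NH4Cl
Reagents that add atoms: none
Why: Lateral (benzylic) lithiation of the ortho-toluate and C-acylation by the Weinreb amide, whose chelated tetrahedral adduct prevents over-addition; the C6 methoxy group shields the ester against self-condensation.

Step 4
Reactants: 5 methyl 3,4,6-trimethoxy-2-(2-oxopropyl)benzoate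
Product: 6 1,2,4-trimethoxynaphthalene-5,7-diol (systematic name 5,6,8-trimethoxynaphthalene-1,3-diol)
Conditions: t-BuOK (2.5 equiv), THF, 0 °C → rt, argon; degassed aq. HCl
Reagents that add atoms: none
Why: Intramolecular Claisen (Dieckmann-type) condensation: the methyl-side enolate attacks the ester (6-exo-trig) and the cyclic 1,3-diketone aromatises to the naphthalenediol dianion, which drives the equilibrium; the air-sensitive diol is carried on directly.

Step 5
Reactants: 6 1,2,4-trimethoxynaphthalene-5,7-diol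
Product: 7 5-hydroxy-1,2,4-trimethoxynaphthalen-7-yl N-isopropylcarbamate
Conditions: iPrNCO (1.05 equiv), Et3N (0.2 equiv), CH2Cl2, 0 °C → rt, argon
Reagents that add atoms: isopropyl isocyanate, CC(C)N=C=O
Why: Base-catalysed addition of a phenol to an isocyanate (carbamoylation); the C5 hydroxyl is hydrogen-bonded to the peri C4 methoxy group and crowded, so one equivalent should react at the free C7 hydroxyl.

Step 6
Reactants: 7 5-hydroxy-1,2,4-trimethoxynaphthalen-7-yl N-isopropylcarbamate
Product: 8 1,2,4,5-tetramethoxynaphthalen-7-yl N-isopropylcarbamate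
Conditions: MeI, K2CO3, acetone, 40 °C
Reagents that add atoms: iodomethane, CI
Why: Williamson methylation of the remaining peri phenol; carbonate deprotonates the phenol but not the carbamate N–H, so the carbamate should stay in place.

Step 7
Reactants: 8 1,2,4,5-tetramethoxynaphthalen-7-yl N-isopropylcarbamate
Product: 11 1,2,4,5-tetramethoxy-6-(trimethylsilyl)naphthalen-7-yl N-isopropylcarbamate, via N-silyl carbamate 9 (not isolated), via doubly silylated carbamate 10 (not isolated)
Conditions: TBSOTf, TMEDA, Et2O, 0 °C → rt; n-BuLi, TMEDA, −78 °C; TMSCl, −78 °C → rt; aq. NaHSO4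
Reagents that add atoms: chlorotrimethylsilane, C[Si](C)(C)Cl
Why: Directed ortho-metalation of an aryl carbamate after transient N-silylation (which prevents N–H deprotonation and loss of isocyanate): C6, flanked by the carbamate and the C5 methoxy group, should be lithiated at −78 °C ahead of C8 and of C3, TMSCl silylates the aryllithium, and the N-silyl group is hydrolysed on bisulfate work-up.

Step 8
Reactants: 11 1,2,4,5-tetramethoxy-6-(trimethylsilyl)naphthalen-7-yl N-isopropylcarbamate
Product: 13 1,2,4,5-tetramethoxy-6-(trimethylsilyl)naphthalen-7-yl trifluoromethanesulfonate, via silyl naphthol 12 (not isolated)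
Conditions: DBU, Et2NH, MeCN, 40 °C; then PhNTf2, rt
Reagents that add atoms: N-phenylbis(trifluoromethanesulfonimide), O=S(=O)(N(c1ccccc1)S(=O)(=O)C(F)(F)F)C(F)(F)F
Why: DBU deprotonates the carbamate N–H and the anion expels the naphthoxide (E1cB-type carbamate cleavage, diethylamine trapping isopropyl isocyanate as a urea); the naphthoxide is then O-sulfonylated by PhNTf2 in the same flask (phenol triflation).

Step 9
Reactants: 14 3,5-dimethoxytoluene
Product: 15 1-(2,4-dimethoxy-6-methylphenyl)ethan-1-one
Conditions: AcCl, AlCl3, CH2Cl2, −10 → 0 °C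
Reagents that add atoms: acetyl chloride, CC(=O)Cl
Why: Friedel–Crafts acylation at the position ortho to methyl (para to one methoxy group, ortho to the other), which should be preferred over the position between the two methoxy groups; low temperature limits ortho-demethylation.

Step 10
Reactants: 15 1-(2,4-dimethoxy-6-methylphenyl)ethan-1-one
Product: 16 methyl 3-(2,4-dimethoxy-6-methylphenyl)-3-oxopropanoate
Conditions: NaH (2.2 equiv), (MeO)2CO, THF, reflux; aq. HCl
Reagents that add atoms: dimethyl carbonate, COC(=O)OC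
Why: Crossed Claisen condensation of the unhindered methyl-ketone enolate with dimethyl carbonate, driven by deprotonation of the β-ketoester product.

Step 11
Reactants: 13 1,2,4,5-tetramethoxy-6-(trimethylsilyl)naphthalen-7-yl trifluoromethanesulfonate; 16 methyl 3-(2,4-dimethoxy-6-methylphenyl)-3-oxopropanoate
Product: 19 methyl 2-[6-(2,4-dimethoxy-6-methylbenzoyl)-1,2,4,5-tetramethoxynaphthalen-7-yl]acetate, via naphthalyne 17 (not isolated), via benzocyclobutenoxide 18 (not isolated)
Conditions: 13 (1.3 equiv), CsF (2.5 equiv), dry MeCN, 80 °C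
Reagents that add atoms: none
Why: Fluoride attacks silicon of 13 and triflate leaves in a 1,2-elimination to give naphthalyne 17; the caesium enolate of 16 adds through its α-carbon to C7, the C6 aryl anion so formed closes onto the ketone carbonyl to give benzocyclobutenoxide 18, and strain-driven cleavage of the bond between the carbinol carbon and the ester-bearing carbon releases the diaryl ketone and an ester enolate that is protonated to 19. The closest known reaction type is the acyl-alkylation of arynes with β-ketoesters (insertion into the α C–C bond), which is established for 3-methoxybenzyne and for aryl ketoesters. The only ring closed is the transient four-membered ring of 18 (4-exo-trig attack of the aryl anion on the carbonyl), which opens again in the same operation, so the product gains no ring. The two stereocentres of 18 are transient and none remains in 19. The step needs regioselective addition to the aryne, which the C5 methoxy group secures: its inductive pull and the resulting aryne distortion direct the nucleophile to the remote carbon C7 and place the anion at C6 next to oxygen. It also needs carbonyl capture at the hindered orsellinoyl ketone to outrun protonation of the C6 anion, which is helped by dry acetonitrile with the ketoester as the only proton source.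

Step 12
Reactants: 19 methyl 2-[6-(2,4-dimethoxy-6-methylbenzoyl)-1,2,4,5-tetramethoxynaphthalen-7-yl]acetate
Product: 20 2-[6-(2,4-dimethoxy-6-methylbenzoyl)-1,2,4,5-tetramethoxynaphthalen-7-yl]acetic acid
Conditions: LiOH, THF/MeOH/H2O, rt; aq. HCl
Reagents that add atoms: lithium hydroxide, [Li+].[OH-]
Why: Saponification of an unhindered methyl ester; the tetra-ortho-substituted diaryl ketone is inert to hydroxide.

Step 13
Reactants: 20 2-[6-(2,4-dimethoxy-6-methylbenzoyl)-1,2,4,5-tetramethoxynaphthalen-7-yl]acetic acid; 21 methyl acetoacetate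
Product: 23 methyl 6-[6-(2,4-dimethoxy-6-methylbenzoyl)-1,2,4,5-tetramethoxynaphthalen-7-yl]-3,5-dioxohexanoate, via acyl imidazolide 22 (not isolated)
Conditions: 20, CDI, THF, rt; then added to the dianion of 21 (3 equiv; NaH then n-BuLi, THF, 0 °C) at −78 → 0 °C; aq. HCl
Reagents that add atoms: none
Why: Activation of the acid as its acyl imidazolide and Claisen-type C-acylation of the acetoacetate dianion at its γ-carbon; excess dianion absorbs the acidic proton of the triketo product, and the tetra-ortho-substituted diaryl ketone is too hindered to be attacked.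

Step 14
Reactants: 23 methyl 6-[6-(2,4-dimethoxy-6-methylbenzoyl)-1,2,4,5-tetramethoxynaphthalen-7-yl]-3,5-dioxohexanoate
Product: 24 6-{[6-(2,4-dimethoxy-6-methylbenzoyl)-1,2,4,5-tetramethoxynaphthalen-7-yl]methyl}-4-hydroxy-2H-pyran-2-one
Conditions: DBU, toluene, 80 °C; aq. HCl
Reagents that add atoms: none
Why: Base-promoted enol-lactonisation of a 3,5-dioxoester (6-exo-trig acyl substitution of the methyl ester by the C5 enol oxygen) to the 4-hydroxy-2-pyranone; aldol attack on the hindered diaryl ketone should not compete.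

Step 15
Reactants: 24 6-{[6-(2,4-dimethoxy-6-methylbenzoyl)-1,2,4,5-tetramethoxynaphthalen-7-yl]methyl}-4-hydroxy-2H-pyran-2-one
Product: 26 CNP0158797.0 (6-{[6-(2,4-dihydroxy-6-methylbenzoyl)-2,5-dihydroxy-1,4-dioxo-1,4-dihydronaphthalen-7-yl]methyl}-4-hydroxy-2H-pyran-2-one), via hexaphenol 25 (not isolated)
Conditions: BBr3 (excess), CH2Cl2, −78 °C → rt; H2O; then air (O2), EtOAc/pH 7 phosphate buffer, rt
Reagents that add atoms: none
Why: Lewis-acid cleavage of all six aryl methyl ethers by BBr3, followed by autoxidation of the liberated 1,2,4-trihydroxy ring A to the 2-hydroxy-1,4-quinone, as in the classical preparation of lawsone from 1,2,4-trihydroxynaphthalene; no metal oxidant meets the enolic pyranone.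

## Compound list

1 | 2,4,5-trimethoxybenzoic acid | COc1cc(OC)c(C(=O)O)cc1OC | starting material
2 | 3,4,6-trimethoxy-2-methylbenzoic acid | Cc1c(OC)c(OC)cc(OC)c1C(=O)O | intermediate
3 | methyl 3,4,6-trimethoxy-2-methylbenzoate | COC(=O)c1c(C)c(OC)c(OC)cc1OC | intermediate
4 | N-methoxy-N-methylacetamide | CON(C)C(C)=O | starting material
5 | methyl 3,4,6-trimethoxy-2-(2-oxopropyl)benzoate | COC(=O)c1c(CC(C)=O)c(OC)c(OC)cc1OC | intermediate
6 | 1,2,4-trimethoxynaphthalene-5,7-diol | COc1c(OC)cc(OC)c2c(O)cc(O)cc12 | intermediate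
7 | 5-hydroxy-1,2,4-trimethoxynaphthalen-7-yl N-isopropylcarbamate | COc1c(OC)cc(OC)c2c(O)cc(OC(=O)NC(C)C)cc12 | intermediate
8 | 1,2,4,5-tetramethoxynaphthalen-7-yl N-isopropylcarbamate | COc1c(OC)cc(OC)c2c(OC)cc(OC(=O)NC(C)C)cc12 | intermediate
9 | 1,2,4,5-tetramethoxynaphthalen-7-yl N-(tert-butyldimethylsilyl)-N-isopropylcarbamate (not isolated) | COc1c(OC)cc(OC)c2c(OC)cc(OC(=O)N(C(C)C)[Si](C)(C)C(C)(C)C)cc12 | intermediate
10 | 1,2,4,5-tetramethoxy-6-(trimethylsilyl)naphthalen-7-yl N-(tert-butyldimethylsilyl)-N-isopropylcarbamate (not isolated) | COc1c(OC)cc(OC)c2c(OC)c([Si](C)(C)C)c(OC(=O)N(C(C)C)[Si](C)(C)C(C)(C)C)cc12 | intermediate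
11 | 1,2,4,5-tetramethoxy-6-(trimethylsilyl)naphthalen-7-yl N-isopropylcarbamate | COc1c(OC)cc(OC)c2c(OC)c([Si](C)(C)C)c(OC(=O)NC(C)C)cc12 | intermediate
12 | 1,2,4,5-tetramethoxy-6-(trimethylsilyl)naphthalen-7-ol (not isolated) | COc1c(OC)cc(OC)c2c(OC)c([Si](C)(C)C)c(O)cc12 | intermediate
13 | 1,2,4,5-tetramethoxy-6-(trimethylsilyl)naphthalen-7-yl trifluoromethanesulfonate | COc1c(OC)cc(OC)c2c(OC)c([Si](C)(C)C)c(OS(=O)(=O)C(F)(F)F)cc12 | intermediate
14 | 3,5-dimethoxytoluene | COc1cc(C)cc(OC)c1 | starting material
15 | 1-(2,4-dimethoxy-6-methylphenyl)ethan-1-one | CC(=O)c1c(C)cc(OC)cc1OC | intermediate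
16 | methyl 3-(2,4-dimethoxy-6-methylphenyl)-3-oxopropanoate | COC(=O)CC(=O)c1c(C)cc(OC)cc1OC | intermediate
17 | 1,2,4,5-tetramethoxy-6,7-didehydronaphthalene, the 5-methoxy-6,7-naphthalyne (not isolated) | COC1=C(OC)C=C(OC)C2=C(OC)C#CC=C12 | intermediate
18 | caesium benzocyclobutenoxide: four-membered ring fused at C6–C7, made of C7, CH(CO2Me), C(O−)(2,4-dimethoxy-6-methylphenyl) and C6; relative configuration undefined, transient (not isolated) | COC(=O)C1c2cc3c(OC)c(OC)cc(OC)c3c(OC)c2C1([O-])c1c(C)cc(OC)cc1OC.[Cs+] | intermediate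
19 | methyl 2-[6-(2,4-dimethoxy-6-methylbenzoyl)-1,2,4,5-tetramethoxynaphthalen-7-yl]acetate | COC(=O)Cc1cc2c(OC)c(OC)cc(OC)c2c(OC)c1C(=O)c1c(C)cc(OC)cc1OC | intermediate
20 | 2-[6-(2,4-dimethoxy-6-methylbenzoyl)-1,2,4,5-tetramethoxynaphthalen-7-yl]acetic acid | OC(=O)Cc1cc2c(OC)c(OC)cc(OC)c2c(OC)c1C(=O)c1c(C)cc(OC)cc1OC | intermediate
21 | methyl acetoacetate | COC(=O)CC(C)=O | starting material
22 | 1-{2-[6-(2,4-dimethoxy-6-methylbenzoyl)-1,2,4,5-tetramethoxynaphthalen-7-yl]acetyl}imidazole (not isolated) | O=C(Cc1cc2c(OC)c(OC)cc(OC)c2c(OC)c1C(=O)c1c(C)cc(OC)cc1OC)n1ccnc1 | intermediate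
23 | methyl 6-[6-(2,4-dimethoxy-6-methylbenzoyl)-1,2,4,5-tetramethoxynaphthalen-7-yl]-3,5-dioxohexanoate | COC(=O)CC(=O)CC(=O)Cc1cc2c(OC)c(OC)cc(OC)c2c(OC)c1C(=O)c1c(C)cc(OC)cc1OC | intermediate
24 | 6-{[6-(2,4-dimethoxy-6-methylbenzoyl)-1,2,4,5-tetramethoxynaphthalen-7-yl]methyl}-4-hydroxy-2H-pyran-2-one | COc1cc(C)c(C(=O)c2c(Cc3cc(O)cc(=O)o3)cc3c(OC)c(OC)cc(OC)c3c2OC)c(OC)c1 | intermediate
25 | 6-{[6-(2,4-dihydroxy-6-methylbenzoyl)-1,2,4,5-tetrahydroxynaphthalen-7-yl]methyl}-4-hydroxy-2H-pyran-2-one (not isolated) | Cc1cc(O)cc(O)c1C(=O)c1c(Cc2cc(O)cc(=O)o2)cc2c(O)c(O)cc(O)c2c1O | intermediate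
26 | CNP0158797.0, 6-{[6-(2,4-dihydroxy-6-methylbenzoyl)-2,5-dihydroxy-1,4-dioxo-1,4-dihydronaphthalen-7-yl]methyl}-4-hydroxy-2H-pyran-2-one (no stereocentres) | Cc1cc(O)cc(O)c1C(=O)c1c(Cc2cc(O)cc(=O)o2)cc2c(c1O)C(=O)C=C(O)C2=O | target

## Step count and risks

Total step count: 15. Longest linear sequence: 13 steps (steps 1–8 and 11–15); steps 9–10 form the convergent branch.

Steps most likely to fail:

1. Step 11 (key step). The C6 aryl anion must close onto a ketone that carries a 2,6-disubstituted aryl group; if protonation of that anion is faster, only α-arylation of the ketoester results and the C6–C(=O) bond is not formed. The fallback makes the two bonds one at a time by known chemistry, setting out from 8 and rejoining the route at 20.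
   - 8 is N-silylated to 9 and lithiated at C6 as in step 7, and the aryllithium is added at −78 °C to 2,4-dimethoxy-6-methylbenzaldehyde to give the N-silyl carbinol F1. This loses the N-silyl group on bisulfate work-up to give the racemic carbinol 6-[(2,4-dimethoxy-6-methylphenyl)(hydroxy)methyl]-1,2,4,5-tetramethoxynaphthalen-7-yl N-isopropylcarbamate F2.
   - Dess–Martin periodinane oxidises F2 to the diaryl ketone carbamate F3.
   - DBU/Et2NH (MeCN, 40 °C) releases the 6-aroyl-7-naphthol F4, which is triflated in the same flask with PhNTf2 to the aryl triflate F5.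
   - Stille coupling of F5 with allyltributylstannane (Pd(PPh3)4, LiCl, DMF, 90 °C) gives the 7-allyl ketone F6.
   - Lemieux–Johnson cleavage (OsO4 cat., NaIO4, 2,6-lutidine, dioxane/H2O) gives the arylacetaldehyde F7.
   - Pinnick oxidation (NaClO2, NaH2PO4, 2-methyl-2-butene, t-BuOH/H2O) gives 20.

2. Step 13. The dianion is a strong base and may deprotonate the arylacetyl imidazolide at its benzylic CH2 (ketene formation, return of 20 on work-up); the activated acyl group may also close onto the neighbouring ketone oxygen. The fallback replaces the basic nucleophile by a neutral one, setting out from 20 and rejoining at 23.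
   - 20 is converted under neutral conditions with 1-chloro-N,N,2-trimethylprop-1-en-1-amine (CH2Cl2, 0 °C) into the acid chloride F8.
   - Mukaiyama-type γ-acylation of 1-methoxy-1,3-bis(trimethylsilyloxy)buta-1,3-diene by F8 (CH2Cl2, −78 °C → rt) gives the silyl ketene acetal F9 (double-bond geometry undefined), which is hydrolysed on aqueous HCl work-up to 23.

3. Step 15. Exhaustive demethylation may stall at the ether para to the ketone on the orsellinoyl ring, and the electron-rich hexaphenol 25 may degrade before it is oxidised cleanly. The fallback puts the oxidation first, setting out from 24 and rejoining at 26.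
   - Brief treatment of 24 with (NH4)2Ce(NO3)6 (2.2 equiv, MeCN/H2O, 0 °C) should oxidatively demethylate ring A to the 2-methoxy-1,4-naphthoquinone F10; the short contact time limits oxidation of the pyranone enol.
   - BBr3 (CH2Cl2, −78 °C → rt) then cleaves the four remaining methyl ethers of F10 (the vinylogous ester at C2, the chelated C5 ether and the two orsellinoyl ethers) to give 26.

## Further compounds

F1 | step 11 | 6-[(2,4-dimethoxy-6-methylphenyl)(hydroxy)methyl]-1,2,4,5-tetramethoxynaphthalen-7-yl N-(tert-butyldimethylsilyl)-N-isopropylcarbamate (racemic, not isolated) | COc1c(OC)cc(OC)c2c(OC)c(C(O)c3c(C)cc(OC)cc3OC)c(OC(=O)N(C(C)C)[Si](C)(C)C(C)(C)C)cc12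
F2 | step 11 | 6-[(2,4-dimethoxy-6-methylphenyl)(hydroxy)methyl]-1,2,4,5-tetramethoxynaphthalen-7-yl N-isopropylcarbamate (racemic) | COc1c(OC)cc(OC)c2c(OC)c(C(O)c3c(C)cc(OC)cc3OC)c(OC(=O)NC(C)C)cc12
F3 | step 11 | 6-(2,4-dimethoxy-6-methylbenzoyl)-1,2,4,5-tetramethoxynaphthalen-7-yl N-isopropylcarbamate | COc1c(OC)cc(OC)c2c(OC)c(C(=O)c3c(C)cc(OC)cc3OC)c(OC(=O)NC(C)C)cc12
F4 | step 11 | (2,4-dimethoxy-6-methylphenyl)(7-hydroxy-1,2,4,5-tetramethoxynaphthalen-6-yl)methanone (not isolated) | COc1c(OC)cc(OC)c2c(OC)c(C(=O)c3c(C)cc(OC)cc3OC)c(O)cc12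
F5 | step 11 | 6-(2,4-dimethoxy-6-methylbenzoyl)-1,2,4,5-tetramethoxynaphthalen-7-yl trifluoromethanesulfonate | COc1c(OC)cc(OC)c2c(OC)c(C(=O)c3c(C)cc(OC)cc3OC)c(OS(=O)(=O)C(F)(F)F)cc12
F6 | step 11 | (7-allyl-1,2,4,5-tetramethoxynaphthalen-6-yl)(2,4-dimethoxy-6-methylphenyl)methanone | C=CCc1cc2c(OC)c(OC)cc(OC)c2c(OC)c1C(=O)c1c(C)cc(OC)cc1OC
F7 | step 11 | 2-[6-(2,4-dimethoxy-6-methylbenzoyl)-1,2,4,5-tetramethoxynaphthalen-7-yl]acetaldehyde | O=CCc1cc2c(OC)c(OC)cc(OC)c2c(OC)c1C(=O)c1c(C)cc(OC)cc1OC
F8 | step 13 | 2-[6-(2,4-dimethoxy-6-methylbenzoyl)-1,2,4,5-tetramethoxynaphthalen-7-yl]acetyl chloride | O=C(Cl)Cc1cc2c(OC)c(OC)cc(OC)c2c(OC)c1C(=O)c1c(C)cc(OC)cc1OC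
F9 | step 13 | 6-[6-(2,4-dimethoxy-6-methylbenzoyl)-1,2,4,5-tetramethoxynaphthalen-7-yl]-1-methoxy-1-(trimethylsilyloxy)hex-1-ene-3,5-dione (not isolated) | COC(O[Si](C)(C)C)=CC(=O)CC(=O)Cc1cc2c(OC)c(OC)cc(OC)c2c(OC)c1C(=O)c1c(C)cc(OC)cc1OC
F10 | step 15 | 6-{[6-(2,4-dimethoxy-6-methylbenzoyl)-2,5-dimethoxy-1,4-dioxo-1,4-dihydronaphthalen-7-yl]methyl}-4-hydroxy-2H-pyran-2-one | COC1=CC(=O)c2c(OC)c(C(=O)c3c(C)cc(OC)cc3OC)c(Cc3cc(O)cc(=O)o3)cc2C1=O
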